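**Plan**

1. Numbering: the right-hand bicycle is numbered as a 1-benzoxepine (O1, C2, C3, C4, C5, C5a, C6, C7, C8, C9, C9a), the decalin as C1′–C8a′. Cuts, in retrosynthetic order: C3=O from CHOH; both tertiary carbinols (C7, C5′) from exocyclic methylenes; the allylic bond C6–CH2 (enolate alkylation with a decalin allylic bromide); O1–C2 (7-endo epoxide opening); C7–C8 (ring closure); C5a–C6 (epoxide opening by an alkynylalane).
2. Enabling feature: O1–C9a–C5a–C6–C7 places the ring-fusion oxygen and the carbinol carbon 1,4 across the cyclohexane, which is a latent γ-butyrolactone. The oxepane oxygen therefore first serves as lactone oxygen, and the carbocycle closes when C8, as an α-sulfonyl carbanion, attacks the lactone carbonyl (future C7). The sulfone then steers the side chain to C6 and is removed.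
3. Decalin half: catalytic asymmetric Diels–Alder (cis-decalin), allylic oxidation, methylenation, enone reduction, vinyl addition, SN2′ bromination (E-alkylidene).
4. Benzoxepine half: geraniol, Sharpless epoxide, alkynylalane opening (quaternary C5a), terminal epoxide, sulfone and lactone, Shi epoxide, carbocycle (key), oxepane, union, desulfonylation, methylenation, double hydration, oxidation.
5. Stereochemistry: C5a and C9a come from the Sharpless epoxidation and the invertive opening; C6 is set by equilibration; C7 and C5′ by equatorial hydration anti to a syn-axial neighbour; C4a′ and C8a′ by the Diels–Alder catalyst; C2′ by enolate protonation; the C3 carbinol is transient.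

Key step: step 13

**Step 1**
Reactants: 1 4,4-dimethylcyclohex-2-en-1-one; 2 isoprene
Product: 3 (4aR,8aS)-4,4,6-trimethyl-3,4,4a,5,8,8a-hexahydronaphthalen-1(2H)-one
Conditions: (S)-1-(2-methylphenyl)-3,3-diphenyltetrahydro-1H,3H-pyrrolo[1,2-c][1,3,2]oxazaborole (10 mol%), AlBr3 (8 mol%), CH2Cl2, −40 → −20 °C
Reagents that add atoms: none
Why: Enantioselective Lewis-acid-catalysed Diels–Alder reaction (Corey-type cationic oxazaborolidine), in which the 2-methyl group of the diene directs its C1 to the enone β-carbon ("para" adduct), suprafacial addition to the ring alkene fixes the cis fusion (C4a, C8a), and the catalyst differentiates the enone faces (the (S)-catalyst is proposed from the shielding model for 2-cycloalkenones; its mirror image would serve if the sense were reversed).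

**Step 2**
Reactants: 3
Product: 4 (4aR,8aS)-5-hydroxy-4,4,6-trimethyl-3,4,4a,5,8,8a-hexahydronaphthalen-1(2H)-one (carbinol configuration open)
Conditions: SeO2 (0.5 equiv), t-BuOOH (3 equiv), CH2Cl2, rt
Reagents that add atoms: tert-butyl hydroperoxide, CC(C)(C)OO
Why: Selenium dioxide allylic oxidation (ene reaction, then [2,3]-sigmatropic shift) should hydroxylate the ring CH2 next to the methyl-bearing alkene carbon while the ketone is untouched at room temperature, and the carbinol configuration is irrelevant because it is oxidised in step 4.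

**Step 3**
Reactants: 4
Product: 5 (4aS,8aR)-2,8,8-trimethyl-5-methylidene-1,4,4a,5,6,7,8,8a-octahydronaphthalen-1-ol (carbinol configuration open)
Conditions: Ph3PCH3Br (2.5 equiv), KOtBu (2.4 equiv), THF, 0 °C → rt
Reagents that add atoms: methyltriphenylphosphonium bromide, C[P+](c1ccccc1)(c1ccccc1)c1ccccc1.[Br-]
Why: Wittig methylenation of the only ketone, run cold to keep the epimerisable ring-fusion carbon next to it intact; the free hydroxyl is carried as its alkoxide.

**Step 4**
Reactants: 5
Product: 6 (4aS,8aR)-2,8,8-trimethyl-5-methylidene-4a,5,6,7,8,8a-hexahydronaphthalen-1(4H)-one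
Conditions: Dess–Martin periodinane, CH2Cl2, 0 °C
Reagents that add atoms: none
Why: Dess–Martin oxidation of the secondary allylic alcohol to the 2-methyl enone; the exocyclic alkene is inert.

**Step 5**
Reactants: 6
Product: 7 (2R,4aS,8aR)-2,8,8-trimethyl-5-methylideneoctahydronaphthalen-1(2H)-one
Conditions: Li, NH3 (l), THF, t-BuOH (1.0 equiv), −78 °C; then NH4Cl
Reagents that add atoms: none
Why: Dissolving-metal reduction of the enone gives the enolate on the C2′ side only, so the ring-fusion carbon C8a′ cannot epimerise, and axial protonation on quench should place the C2′ methyl equatorial (2R), which is also the more stable epimer.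

**Step 6**
Reactants: 7
Product: 8 (2R,4aS,8aR)-1-ethenyl-2,8,8-trimethyl-5-methylidenedecahydronaphthalen-1-ol (carbinol configuration open)
Conditions: CH2=CHMgBr, CeCl3, THF, −78 → 0 °C
Reagents that add atoms: vinylmagnesium bromide, C=C[Mg]Br
Why: Organocerium 1,2-addition to a hindered, enolisable ketone without enolisation; the new carbinol stereocenter is lost in step 7, so either face serves.

**Step 7**
Reactants: 8
Product: 9 (1E,2R,4aS,8aR)-1-(2-bromoethylidene)-2,8,8-trimethyl-5-methylidenedecahydronaphthalene
Conditions: PBr3 (0.4 equiv), pyridine (0.1 equiv), Et2O, −20 → 0 °C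
Reagents that add atoms: phosphorus tribromide, BrP(Br)Br
Why: SN2′ bromination of a tertiary vinyl carbinol with allylic transposition, in which allylic 1,3-strain should turn the CH2Br arm toward C2′ (CHMe) and away from C8a′ with its neighbouring quaternary C8′, giving the E-alkylidene.

**Step 8**
Reactants: 10 geraniol
Product: 11 (2S,3S)-2,3-epoxygeraniol
Conditions: Ti(OiPr)4 (5 mol%), L-(+)-diethyl tartrate (6 mol%), t-BuOOH, 4 Å molecular sieves, CH2Cl2, −20 °C
Reagents that add atoms: tert-butyl hydroperoxide, CC(C)(C)OO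
Why: Sharpless asymmetric epoxidation of the allylic alcohol, in which the L-(+)-tartrate ligand should deliver the (2S,3S)-epoxide and thereby set both future ring-fusion centres (C9a and, after inversion, C5a).

**Step 9**
Reactants: 11
Product: 12 (2R,3S)-3-(ethoxyethynyl)-3,7-dimethyloct-6-ene-1,2-diol
Conditions: ethoxyacetylene, n-BuLi, then Et2AlCl, toluene, 0 °C; add 11, 0 °C → rt; aq. KNaC4H4O6
Reagents that add atoms: ethoxyacetylene, C#COCC
Why: Alkynylalane opening of a 2,3-epoxy alcohol at C3 (aluminium-alkoxide-directed, with inversion at the tertiary carbon, using the ethoxyethynylalane of the classical lactone annulation) creates the quaternary stereocenter (future C5a, S) while the carbinol carbon (future C9a) keeps its configuration.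

**Step 10**
Reactants: 12
Product: 13 (2R)-2-[(3S)-1-ethoxy-3,7-dimethyloct-6-en-1-yn-3-yl]oxirane
Conditions: NaH (2.2 equiv), N-tosylimidazole (1.05 equiv), THF, 0 °C → rt
Reagents that add atoms: none
Why: One-pot epoxide formation from a 1,2-diol by selective sulfonylation of the primary hydroxyl and Williamson closure by the secondary alkoxide; no bond to the stereocenter is broken and the ynol ether is stable to base.

**Step 11**
Reactants: 13
Product: 15 (4S,5S)-4-methyl-4-(4-methylpent-3-en-1-yl)-5-[2-(phenylsulfonyl)ethyl]dihydrofuran-2(3H)-one, via hydroxy sulfone ynol ether 14 (not isolated)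
Conditions: PhSO2CH3, n-BuLi, THF/DMPU, −78 °C → rt; then 1 M HCl, THF, 0 °C → rt
Reagents that add atoms: methyl phenyl sulfone, CS(=O)(=O)c1ccccc1; water, O
Why: The α-sulfonyl carbanion opens the terminal epoxide at its CH2 (installing future C8 with its activator), and dilute acid then protonates the ynol ether to a ketene-type cation that the neighbouring hydroxyl traps and water hydrolyses to the γ-lactone (ynol ether lactone annulation), which ties the future O1 to the future C7 carbonyl.

**Step 12**
Reactants: 15
Product: 16 (4S,5S)-4-{2-[(2R)-3,3-dimethyloxiran-2-yl]ethyl}-4-methyl-5-[2-(phenylsulfonyl)ethyl]dihydrofuran-2(3H)-one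
Conditions: 1,2:4,5-di-O-isopropylidene-β-D-erythro-2,3-hexodiulo-2,6-pyranose (30 mol%), KHSO5, K2CO3, Bu4NHSO4, MeCN/CH2(OMe)2/aq. Na2B4O7, 0 °C
Reagents that add atoms: potassium peroxymonosulfate, [K+].[O-]S(=O)(=O)OO
Why: Shi epoxidation (dioxirane from the fructose-derived ketone) of the only alkene should give the (R)-epoxide through the spiro transition state; this carbinol centre is transient because C3 ends as a ketone.

**Step 13**
Reactants: 16
Product: 18 (4S,5S)-5-{2-[(2R)-3,3-dimethyloxiran-2-yl]ethyl}-4-hydroxy-5-methyl-2-(phenylsulfonyl)cyclohexan-1-one (epimers at the sulfonyl carbon), via bridged hemiketal alkoxide 17 (not isolated)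
Conditions: KN(SiMe3)2 (2.2 equiv), THF, −78 → −20 °C; AcOH, −78 °C
Reagents that add atoms: none
Why: Mechanism: the amide base removes a proton from the unhindered α-sulfonyl CH2 (future C8), the carbanion adds across the five-membered ring to the lactone carbonyl (future C7) to give the 7-oxabicyclo[2.2.1]heptan-1-olate 17, this collapses by expelling the C9a alkoxide, and the β-keto sulfone is at once deprotonated, which makes the acyl transfer from oxygen to carbon irreversible. The closest known reaction type is the Claisen/Dieckmann-type acylation of α-sulfonyl carbanions by esters and lactones to give β-keto sulfones. The cyclohexane (C5a–C6–C7–C8–C9–C9a) closes in the 6-exo-trig mode on the carbonyl carbon. The only new stereocenter is the sulfonyl-bearing C8, which is labile and removed in step 16, whereas C5a and C9a pass unchanged from the lactone, so the event needs no stereocontrol. The selectivity needed is deprotonation at the sulfone CH2 and not productively at the lactone CH2, and no attack on the epoxide: the lactone CH2 is neopentyl (next to quaternary C5a), its enolate has no productive pathway and re-equilibrates, and the potassium alkoxide should not open the trisubstituted epoxide at low temperature before the acidic quench. In one operation the event builds the carbocycle, frees the C9a hydroxyl for oxepane formation, and leaves the C7 ketone and the sulfone that together direct the side chain to C6.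

**Step 14**
Reactants: 18
Product: 19 (3R,5aS,9aS)-3-hydroxy-2,2,5a-trimethyl-8-(phenylsulfonyl)octahydro-1-benzoxepin-7(2H)-one (epimers at C8)
Conditions: (+)-camphor-10-sulfonic acid (0.2 equiv), CH2Cl2, 0 °C
Reagents that add atoms: none
Why: Acid-catalysed hydroxy-epoxide cyclisation, in which the C9a hydroxyl should open the protonated epoxide at its tertiary carbon (7-endo, Markovnikov) to give the 2,2-dimethyloxepane; the trans ring fusion is preset by C5a and C9a and the C3 hydroxyl keeps the epoxide configuration.

**Step 15**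
Reactants: 19; 9
Product: 20 (6R)-6-{(2E)-2-[(2R,4aS,8aR)-2,8,8-trimethyl-5-methylideneoctahydronaphthalen-1(2H)-ylidene]ethyl} derivative of 19
Conditions: LiN(iPr)2 (3.3 equiv), THF/DMPU, −78 → −10 °C; then 9, −78 → 0 °C
Reagents that add atoms: none
Why: γ-Alkylation of a β-keto sulfone dianion (Weiler-type): after the hydroxyl and C8–H are deprotonated the third equivalent removes a C6 proton, the more basic C6 terminus displaces the allylic bromide (SN2), and the electrophile should enter anti to the axial C5a methyl to give the 6-epimer.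

**Step 16**
Reactants: 20
Product: 22 (3R,5aS,6S,9aS)-3-hydroxy-2,2,5a-trimethyl-6-{(2E)-2-[(2R,4aS,8aR)-2,8,8-trimethyl-5-methylideneoctahydronaphthalen-1(2H)-ylidene]ethyl}octahydro-1-benzoxepin-7(2H)-one, via 6-epi ketone 21 (not isolated)
Conditions: Al(Hg), THF/H2O (9:1), rt; then NaOMe (0.3 equiv), MeOH, rt
Reagents that add atoms: none
Why: Reductive desulfonylation of the β-keto sulfone by aluminium amalgam gives the C7 ketone, and base then equilibrates the enolisable C6 centre toward the epimer with the equatorial side chain (axial protonation anti to the C5a methyl; the axial epimer carries two syn-axial interactions), which is the target configuration, the minor epimer being recycled.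

**Step 17**
Reactants: 22
Product: 23 7-methylidene analogue of 22 (C7=CH2 in place of C7=O)
Conditions: Ph3PCH3Br, KOtBu, toluene, rt → 60 °C
Reagents that add atoms: methyltriphenylphosphonium bromide, C[P+](c1ccccc1)(c1ccccc1)c1ccccc1.[Br-]
Why: Wittig methylenation of a cyclohexanone next to a quaternary centre, as practised on 8-oxo-labdane-type ketones; no stereocenter is formed and the ketone enters already equilibrated at C6.

**Step 18**
Reactants: 23
Product: 25 triol (3R)-alcohol of the target, via bis-organomercurial triol 24 (not isolated)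
Conditions: Hg(OAc)2 (2.2 equiv), THF/H2O (1:1), 0 °C; then 3 M NaOH, NaBH4, 0 °C
Reagents that add atoms: water, O
Why: Oxymercuration–demercuration should hydrate the two 1,1-disubstituted exocyclic alkenes in preference to the hindered trisubstituted one (Markovnikov hydration), with water attacking each tertiary carbon from the equatorial side because the axial side is blocked by a syn-axial substituent (the C5a methyl for C7, C1′ for C5′), so that both hydroxyls end equatorial and both new methyls axial as in the target.

**Step 19**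
Reactants: 25
Product: 26 target CNP0232921.1
Conditions: Dess–Martin periodinane, CH2Cl2, 0 °C → rt
Reagents that add atoms: none
Why: Dess–Martin oxidation of the only secondary alcohol to the C3 ketone; the two tertiary alcohols, the ether and the alkene are inert.

**Compound list**

1 | 4,4-dimethylcyclohex-2-en-1-one | CC1(C)CCC(=O)C=C1 | starting material
2 | isoprene (2-methylbuta-1,3-diene) | CC(=C)C=C | starting material
3 | (4aR,8aS)-4,4,6-trimethyl-3,4,4a,5,8,8a-hexahydronaphthalen-1(2H)-one, cis-fused | CC1=CC[C@H]2[C@@H](C1)C(C)(C)CCC2=O | intermediate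
4 | (4aR,8aS)-5-hydroxy-4,4,6-trimethyl-3,4,4a,5,8,8a-hexahydronaphthalen-1(2H)-one, C5 configuration open | CC1=CC[C@H]2[C@@H](C1O)C(C)(C)CCC2=O | intermediate
5 | (4aS,8aR)-2,8,8-trimethyl-5-methylidene-1,4,4a,5,6,7,8,8a-octahydronaphthalen-1-ol, C1 configuration open | CC1=CC[C@H]2[C@@H](C1O)C(C)(C)CCC2=C | intermediate
6 | (4aS,8aR)-2,8,8-trimethyl-5-methylidene-4a,5,6,7,8,8a-hexahydronaphthalen-1(4H)-one | CC1=CC[C@H]2[C@@H](C1=O)C(C)(C)CCC2=C | intermediate
7 | (2R,4aS,8aR)-2,8,8-trimethyl-5-methylideneoctahydronaphthalen-1(2H)-one | C[C@@H]1CC[C@H]2[C@@H](C1=O)C(C)(C)CCC2=C | intermediate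
8 | (2R,4aS,8aR)-1-ethenyl-2,8,8-trimethyl-5-methylidenedecahydronaphthalen-1-ol, C1 configuration open | C[C@@H]1CC[C@H]2[C@@H](C1(O)C=C)C(C)(C)CCC2=C | intermediate
9 | (1E,2R,4aS,8aR)-1-(2-bromoethylidene)-2,8,8-trimethyl-5-methylidenedecahydronaphthalene | C[C@@H]1CC[C@H]2[C@@H](/C1=C/CBr)C(C)(C)CCC2=C | intermediate
10 | geraniol | CC(C)=CCC/C(C)=C/CO | starting material
11 | (2S,3S)-2,3-epoxygeraniol | OC[C@@H]1O[C@@]1(C)CCC=C(C)C | intermediate
12 | (2R,3S)-3-(ethoxyethynyl)-3,7-dimethyloct-6-ene-1,2-diol | OC[C@H](O)[C@@](C#COCC)(C)CCC=C(C)C | intermediate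
13 | (2R)-2-[(3S)-1-ethoxy-3,7-dimethyloct-6-en-1-yn-3-yl]oxirane | C1O[C@@H]1[C@@](C#COCC)(C)CCC=C(C)C | intermediate
14 | (3S,4S)-4-(ethoxyethynyl)-4,8-dimethyl-1-(phenylsulfonyl)non-7-en-3-ol | O=S(=O)(CC[C@H](O)[C@@](C#COCC)(C)CCC=C(C)C)c1ccccc1 | intermediate
15 | (4S,5S)-4-methyl-4-(4-methylpent-3-en-1-yl)-5-[2-(phenylsulfonyl)ethyl]dihydrofuran-2(3H)-one | O=C1C[C@](C)(CCC=C(C)C)[C@H](CCS(=O)(=O)c2ccccc2)O1 | intermediate
16 | (4S,5S)-4-{2-[(2R)-3,3-dimethyloxiran-2-yl]ethyl}-4-methyl-5-[2-(phenylsulfonyl)ethyl]dihydrofuran-2(3H)-one | O=C1C[C@](C)(CC[C@H]2OC2(C)C)[C@H](CCS(=O)(=O)c3ccccc3)O1 | intermediate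
17 | potassium 7-oxabicyclo[2.2.1]heptan-1-olate adduct of 16 (bridgeheads: future C7 and C9a) | [K+].[O-]C12C[C@](C)(CC[C@H]3OC3(C)C)[C@@H](O1)CC2S(=O)(=O)c1ccccc1 | intermediate
18 | (4S,5S)-5-{2-[(2R)-3,3-dimethyloxiran-2-yl]ethyl}-4-hydroxy-5-methyl-2-(phenylsulfonyl)cyclohexan-1-one, C2 epimers | O=C1C[C@](C)(CC[C@H]2OC2(C)C)[C@@H](O)CC1S(=O)(=O)c3ccccc3 | intermediate
19 | (3R,5aS,9aS)-3-hydroxy-2,2,5a-trimethyl-8-(phenylsulfonyl)octahydro-1-benzoxepin-7(2H)-one, trans-fused, C8 epimers | O=C1C[C@]2(C)CC[C@@H](O)C(C)(C)O[C@H]2CC1S(=O)(=O)c3ccccc3 | intermediate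
20 | (6R)-6-alkylated β-keto sulfone: 19 carrying at C6, trans to the C5a methyl, the (E)-2-(decalinylidene)ethyl chain from 9 | C[C@@H]1CC[C@H]2[C@@H](/C1=C/C[C@@H]1[C@]3(C)CC[C@@H](O)C(C)(C)O[C@H]3CC(S(=O)(=O)c4ccccc4)C1=O)C(C)(C)CCC2=C | intermediate
21 | (6R)-ketone, 6-epimer of 22 | C[C@@H]1CC[C@H]2[C@@H](/C1=C/C[C@@H]1[C@]3(C)CC[C@@H](O)C(C)(C)O[C@H]3CCC1=O)C(C)(C)CCC2=C | intermediate
22 | (3R,5aS,6S,9aS)-3-hydroxy-2,2,5a-trimethyl-6-{(2E)-2-[(2R,4aS,8aR)-2,8,8-trimethyl-5-methylideneoctahydronaphthalen-1(2H)-ylidene]ethyl}octahydro-1-benzoxepin-7(2H)-one | C[C@@H]1CC[C@H]2[C@@H](/C1=C/C[C@H]1[C@]3(C)CC[C@@H](O)C(C)(C)O[C@H]3CCC1=O)C(C)(C)CCC2=C | intermediate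
23 | 7-methylidene analogue of 22 (two exocyclic methylenes, C7 and C5′) | C[C@@H]1CC[C@H]2[C@@H](/C1=C/C[C@H]1[C@]3(C)CC[C@@H](O)C(C)(C)O[C@H]3CCC1=C)C(C)(C)CCC2=C | intermediate
24 | bis(acetoxymercuriomethyl) triol (HgOAc on both new CH2 groups, hydroxyls at C7 and C5′ equatorial) | C[C@@H]1CC[C@H]2[C@@H](/C1=C/C[C@H]1[C@]3(C)CC[C@@H](O)C(C)(C)O[C@H]3CC[C@]1(C[Hg]OC(C)=O)O)C(C)(C)CC[C@]2(C[Hg]OC(C)=O)O | intermediate
25 | triol: (3R)-3-hydroxy analogue of the target | C[C@@H]1CC[C@H]2[C@@H](/C1=C/C[C@H]1[C@]3(C)CC[C@@H](O)C(C)(C)O[C@H]3CC[C@]1(C)O)C(C)(C)CC[C@]2(C)O | intermediate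
26 | CNP0232921.1: (5aS,6S,7S,9aS)-7-hydroxy-6-{(2E)-2-[(2R,4aS,5S,8aR)-5-hydroxy-2,5,8,8-tetramethyloctahydronaphthalen-1(2H)-ylidene]ethyl}-2,2,5a,7-tetramethyloctahydro-1-benzoxepin-3(2H)-one | C[C@@H]1CC[C@H]2[C@@H](/C1=C/C[C@H]1[C@]3(C)CCC(=O)C(C)(C)O[C@H]3CC[C@]1(C)O)C(C)(C)CC[C@]2(C)O | target

**Step count and risks**

Total steps: 19. Longest linear sequence: 12 steps (geraniol to the target, steps 8–19; the decalin branch, steps 1–7 followed by 15–19, is equally long).

Steps most likely to fail:

Step 14. The hydroxyl may attack the secondary epoxide carbon (6-exo) and give a tetrahydropyran instead of the oxepane. Fallback: the ether is closed by Markovnikov alkoxymercuration instead of epoxide opening. The route sets out from 15, leaving out step 12. The conditions of step 13 convert 15 into hydroxy alkene keto sulfone F1. Hg(O2CCF3)2 in CH3NO2 at 0 °C should then join the C9a oxygen to the tertiary alkene carbon (7-endo) and give the C3-mercurated oxepane F2. Oxidative demercuration (O2, NaBH4, DMF) should give 19 together with its C3 epimer F3. The route is rejoined at 19; the epimer converges with it because C3 ends as a ketone.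

Step 16. The thermodynamic preference between the C6 epimers may be too small, so that equilibration leaves much of the wrong epimer. Fallback: kinetic control in place of equilibration. The route sets out from 20, which is converted once more into its dianion (LiN(iPr)2, THF/DMPU, −78 → 0 °C) and quenched with AcOH at −78 °C. Protonation of the C6 terminus anti to the axial C5a methyl should give the (6S)-β-keto sulfone F4. Its desulfonylation with Al(Hg) at 0 °C without base gives 22, where the route is rejoined.

Step 1. The β-neopentyl enone may turn over slowly and be poorly face-differentiated by the chiral Lewis acid. Fallback: racemic synthesis and resolution. Starting again from 1 and 2, AlCl3 in toluene gives the cis adduct as the racemate, that is 3 together with its enantiomer ent-adduct F5. The enantiomers are separated by preparative chromatography on a chiral stationary phase, and the route is rejoined at 3.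

**Further compounds**

F1 | step 14 | (4S,5S)-4-hydroxy-5-methyl-5-(4-methylpent-3-en-1-yl)-2-(phenylsulfonyl)cyclohexan-1-one | O=C1C[C@](C)(CCC=C(C)C)[C@@H](O)CC1S(=O)(=O)c2ccccc2
F2 | step 14 | (5aS,9aS)-2,2,5a-trimethyl-8-(phenylsulfonyl)-3-(trifluoroacetoxymercurio)octahydro-1-benzoxepin-7(2H)-one | O=C1C[C@]2(C)CCC([Hg]OC(=O)C(F)(F)F)C(C)(C)O[C@H]2CC1S(=O)(=O)c3ccccc3
F3 | step 14 | (3S,5aS,9aS)-3-hydroxy-2,2,5a-trimethyl-8-(phenylsulfonyl)octahydro-1-benzoxepin-7(2H)-one (C3 epimer of 19) | O=C1C[C@]2(C)CC[C@H](O)C(C)(C)O[C@H]2CC1S(=O)(=O)c3ccccc3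
F4 | step 16 | (6S)-epimer of 20 | C[C@@H]1CC[C@H]2[C@@H](/C1=C/C[C@H]1[C@]3(C)CC[C@@H](O)C(C)(C)O[C@H]3CC(S(=O)(=O)c4ccccc4)C1=O)C(C)(C)CCC2=C
F5 | step 1 | (4aS,8aR)-4,4,6-trimethyl-3,4,4a,5,8,8a-hexahydronaphthalen-1(2H)-one (enantiomer of 3) | CC1=CC[C@@H]2[C@H](C1)C(C)(C)CCC2=O
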